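Q, the product of Z and E, climbed in the north-west run to 0.0222 M at 24 min and was levelling off there. In the north run, charged with 0.0500 M of Q from the start, it fell to 0.0362 M, so I read the step as running both ways.

| flask | Z | E | Q | time |
|---|---|---|---|---|
| north-west | 0.100 M | 0.300 M |  |  |
| south-west | 0.0500 M | 0.250 M |  |  |
| north | 0.100 M | 0.300 M | 0.0500 M |  |
| east | 0.100 M | 0.450 M |  |  |
| south-east | 0.100 M | 0.900 M |  | 24 min |

| run | time / min | [Q] / M |
|---|---|---|
| north-west run | 1.4 | 0.0033 |
| north-west run | 4.1 | 0.0086 |
| north-west run | 7.9 | 0.0123 |
| north-west run | 13 | 0.0197 |
| north-west run | 18 | 0.0211 |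
| north-west run | 24 | 0.0222 |
| south-west run | 1.4 | 0.0020 |
| south-west run | 4.1 | 0.0037 |
| south-west run | 7.9 | 0.0077 |
| south-west run | 13 | 0.0089 |
| south-west run | 18 | 0.0095 |
| south-west run | 24 | 0.0099 |
| north run | 1.4 | 0.0484 |
| north run | 4.1 | 0.0449 |
| north run | 7.9 | 0.0442 |
| north run | 13 | 0.0397 |
| north run | 18 | 0.0383 |
| north run | 24 | 0.0362 |
| east run | 1.4 | 0.0040 |
| east run | 4.1 | 0.0115 |
| east run | 7.9 | 0.0169 |
| east run | 13 | 0.0215 |
| east run | 18 | 0.0243 |
| east run | 24 | 0.0260 |

(scatter of a reading: 5 × 10⁻⁴ M)

- the power of [E] that the first rate follows, about the charge of the north-west run; measure it at two percent of Z made into Q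
- the power of [Z] that the first rate follows, about the charge of the north-west run; measure it at two percent of Z made into Q (one fixed amount of Q, the same in the runs compared)
- Q in the south-east run at 24 min, as a share of the Z charged

- Overall: Z + E -> Q.
- Constant volume, constant temperature.
- A reading of a species includes what of it is bound.
- An order is taken over about fifteen percent of the charge, up and down.

To see what E does, I divided one rate by another. The north-west and east runs hold the same Z, and the Q made by the second reading, over the same time, is a mean rate in each, so time drops out of the ratio. I summed the first two readings of each run, and the east run stood at 1.30 times the north-west run on 1.50 times the E. Their logarithms divided give 0.652, the E power: the number that turns a ratio of E into a ratio of rates at fixed Z, usually called the apparent order in E. It is a reading, and it carries the scatter.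

The south-west run has half the Z and somewhat less E. Its first two readings stood at 0.479 of the north-west sum, and dividing out 0.888 for E left 0.539, which gave me a Z power of 0.890.

The south-east run holds 3.00 times the north-west E, so by the E power its forward rate should gain 2.05. The last north-west reading, set over the Z charged less that Q, gave a ratio of 0.285. I assumed that the back step ignores E and that the south-east run at 24 min stands as level as the north-west run, so that ratio gains the same factor, and my reckoning put Q at 36.9% of the Z charged.

The forecast gave 0.6 for E, 1 for Z and 34.5% for Q, between 31% and 39%, on this ground: “I suspect E is mostly tied up (dimer-like), with a small active monomer, rather than simple saturation.” My figure for Q was higher than the forecast's.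

    Z + E ⇌ Q (0.8640 M⁻¹ min⁻¹, 0.05478 min⁻¹)
    Q + E → L (0.6120 M⁻¹ min⁻¹)
    2 E ⇌ E2, settled at all times (155.0 M⁻¹)

The flask gave 0.55 for E, 1.1 for Z and 28.7% for Q, which is 5.8 percentage points under the forecast. At an E power of 0.652, my reckoning counted the south-east charge of 3.00 times the E as 2.05 times, and the scheme shows part of the E parked as E2. That parking is the reason Q survives in the south-east run: the same run with it taken away holds 0.0253% of the Z as Q at 24 min, against 28.7%.

All runs were computed on assumed constants.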